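**Plan**
Numbering: O1, C2 (aryl), C3 (methyl), C3a, C4–C7, C7a; ring A is the benzo ring, ring B the pendant aryl ring, ring C the dihydrofuran.
Enabling feature: C7a of ring A carries O1 and is bonded to C3a, so the C3a–C7a edge is the α-carbon and carbonyl carbon of a γ-butyrolactone, whose vinylketene silyl acetal is the diene C7a=C3a–C4=C5.
Retrosynthesis: TIPS off, propenyl back to allyl, C7–OMe back to C7–CHO; ring A is then cut at C5–C6 and C7–C7a (diene plus propynal, less silanol). C3a=C4 goes back to an aldol with pent-4-enal, the lactone to a homoallylic alcohol, and C2–C3 to a crotylboration.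
Forward: ring C is made first as the trans lactone (steps 1–4), the C4–C5 chain is attached and converted into the silyl dienol ether (steps 5–7), ring A is closed and aromatised (step 8), then C7 and the side chain are adjusted (steps 9–12).
Stereochemistry: C2 and C3 are set together in step 2 by a chiral phosphoric acid-catalysed anti crotylboration and are not touched afterwards; the E propenyl geometry comes from thermodynamic control in step 11.

Key step: step 8

Abbreviation: Ar = 3,4-dimethoxy-5-(triisopropylsilyloxy)phenyl.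
Assumption: the facial preference of TRIP-type phosphoric acids with aryl aldehydes ((R)-acid giving (R)-carbinols) is taken to hold for aldehyde 2, so the (S)-acid is specified for the (1S,2S)-alcohol.

Step 1
Reactants: 1 3-hydroxy-4,5-dimethoxybenzaldehyde
Product: 2 3,4-dimethoxy-5-(triisopropylsilyloxy)benzaldehyde
Conditions: TIPSCl, imidazole, DMF, 23 °C
Reagents that add atoms: triisopropylsilyl chloride, CC(C)[Si](Cl)(C(C)C)C(C)C
Why: Imidazole-mediated silylation of the phenol; the hindered TIPS aryl ether is chosen because it should survive the amide bases, the mild acid and the K2CO3 used later and still leave with fluoride in step 12.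

Step 2
Reactants: 2 3,4-dimethoxy-5-(triisopropylsilyloxy)benzaldehyde; 3 (E)-crotylboronic acid pinacol ester
Product: 5 (1S,2S)-1-Ar-2-methylbut-3-en-1-ol, via O-pinacolboryl ether 4 (not isolated)
Conditions: (S)-3,3'-bis(2,4,6-triisopropylphenyl)-1,1'-binaphthyl-2,2'-diyl hydrogen phosphate [(S)-TRIP, 5 mol %], 4 Å molecular sieves, toluene, −30 °C; aqueous work-up
Reagents that add atoms: (E)-crotylboronic acid pinacol ester 3, C/C=C/CB1OC(C)(C)C(C)(C)O1
Why: Chiral phosphoric acid-catalysed crotylboration: the acid activates the boronate by hydrogen bonding, the closed six-membered chair transition state transfers the E geometry of 3 into the anti (1S,2S) relationship and the catalyst pocket selects the aldehyde face, so C2 and C3 of the target are both set here.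

Step 3
Reactants: 5 (1S,2S)-1-Ar-2-methylbut-3-en-1-ol
Product: 7 (1S,2S)-1-Ar-2-methylbutane-1,4-diol, via B-alkyl-9-BBN adduct 6 (not isolated)
Conditions: 9-BBN (2.5 equiv), THF, 0 → 23 °C; then NaBO3·4H2O, THF/H2O, 23 °C
Reagents that add atoms: sodium perborate tetrahydrate NaBO3·4H2O, [Na+].[Na+].O[B-]1(O)OO[B-](O)(O)OO1
Why: Anti-Markovnikov hydroboration of the terminal alkene with 9-BBN and oxidation of the C–B bond with retention give the primary alcohol without touching the stereocentres; perborate is used instead of NaOH/H2O2 to spare the base-labile aryl silyl ether.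

Step 4
Reactants: 7 (1S,2S)-1-Ar-2-methylbutane-1,4-diol
Product: 9 (4S,5S)-5-Ar-4-methyldihydrofuran-2(3H)-one, via lactol 8 (not isolated)
Conditions: TEMPO (20 mol %), PhI(OAc)2 (2.5 equiv), CH2Cl2, 23 °C
Reagents that add atoms: none
Why: TEMPO/PhI(OAc)2 oxidative lactonisation of a 1,4-diol: the oxoammonium salt oxidises the unhindered primary alcohol in preference to the secondary benzylic one, the hydroxy aldehyde closes to lactol 8 and a second oxidation gives the γ-lactone, so that C7a, C3a, C3, C2 and O1 are in place with the trans relationship unchanged.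

Step 5
Reactants: 9 (4S,5S)-5-Ar-4-methyldihydrofuran-2(3H)-one; 10 pent-4-enal
Product: 12 (4S,5S)-5-Ar-3-(1-hydroxypent-4-enyl)-4-methyldihydrofuran-2(3H)-one (diastereomer mixture), via lithium enolate 11 (not isolated)
Conditions: LiN(iPr)2, THF, −78 °C; then 10; AcOH quench
Reagents that add atoms: pent-4-enal 10, C=CCCC=O
Why: Aldol addition of the lithium enolate, formed at the only α-CH2, attaches C4, C5 and the future allyl group; the configuration at the two new carbons is irrelevant because both become sp2 in steps 6 and 7, and C3 is not enolisable.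

Step 6
Reactants: 12 (4S,5S)-5-Ar-3-(1-hydroxypent-4-enyl)-4-methyldihydrofuran-2(3H)-one
Product: 14 (3E,4S,5S)-5-Ar-4-methyl-3-(pent-4-enylidene)dihydrofuran-2(3H)-one, via mesylate 13 (not isolated)
Conditions: MsCl, Et3N, CH2Cl2, 0 °C; then DBU, 23 °C
Reagents that add atoms: none
Why: Mesylation followed by E1cB elimination completes the aldol condensation and should give mainly the E exocyclic enoate (any Z isomer converges on the same dienolate in step 7); the C3 methine is only cross-conjugated and should not be deprotonated by DBU.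

Step 7
Reactants: 14 (3E,4S,5S)-5-Ar-4-methyl-3-(pent-4-enylidene)dihydrofuran-2(3H)-one
Product: 16 tert-butyl{[(4S,5S)-5-Ar-4-methyl-3-[(1E)-penta-1,4-dien-1-yl]-4,5-dihydrofuran-2-yl]oxy}dimethylsilane, via lithium dienolate 15 (not isolated)
Conditions: LiN(iPr)2, THF/DMPU, −78 °C; TBSCl, −78 → 0 °C; non-aqueous work-up (pentane, filtration), used crude
Reagents that add atoms: tert-butyldimethylsilyl chloride, CC(C)(C)[Si](C)(C)Cl
Why: Vinylogous enolisation: the amide removes a γ-proton at C5 to give the extended dienolate, which TBSCl silylates on oxygen in the presence of DMPU, the standard preparation of 1-alkoxy-1-silyloxy-1,3-dienes from enoates; allylic strain against the C3 substituents is expected to turn the allyl group outward and give the E C4=C5 bond.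

Step 8
Reactants: 16 tert-butyldimethylsilyl dienol ether (diene C7a=C3a–C4=C5); 17 propynal
Product: 19 (2S,3S)-5-allyl-2-Ar-3-methyl-2,3-dihydrobenzofuran-7-carbaldehyde, via cycloadduct 18 (not isolated)
Conditions: 17 (freshly distilled, 1.5 equiv), toluene, 0 → 60 °C; then CSA (5 mol %), 23 °C, anhydrous
Reagents that add atoms: propynal 17, C#CC=O
Why: The diene, whose HOMO is raised by the two oxygens on C7a and has its largest coefficient at C5, adds to the electrophilic terminal carbon of propynal, so C5–C6 forms ahead of C7a–C7 in a concerted asynchronous [4+2] cycloaddition to 18; catalytic acid then ionises the exocyclic C7a–OSi bond with help from the O1 lone pair and the resulting cyclohexadienyl cation loses H5 to give the arene. The closest known reaction type is the Diels–Alder benzannulation of 1-alkoxy-1-silyloxy-1,3-dienes (vinylketene silyl acetals) with acetylenic carbonyl compounds, aromatised by loss of silanol. Ring A is the only ring closed, by intermolecular [4+2] annulation onto the C3a–C7a edge of ring C, with both new bonds formed in the one cycloaddition. No lasting stereocentre is created, since C5 and C7a of 18 become sp2 on aromatisation, and C2 and C3 lie outside the diene and are not acidified. The step needs three selectivities: regiochemistry, secured by the ketene acetal polarisation and the formyl group, which places CHO on C7; reaction at the alkyne and not the carbonyl, secured by running without a Lewis acid; and loss of silanol and not opening at O1, secured by the better leaving group and the cyclic oxocarbenium pathway under anhydrous acid.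

Step 9
Reactants: 19 (2S,3S)-5-allyl-2-Ar-3-methyl-2,3-dihydrobenzofuran-7-carbaldehyde
Product: 21 (2S,3S)-5-allyl-2-Ar-3-methyl-2,3-dihydrobenzofuran-7-ol, via aryl formate 20 (not isolated)
Conditions: 30% aq. H2O2 (1.5 equiv), KHSO4 (10 mol %), MeOH/THF, 23 °C
Reagents that add atoms: hydrogen peroxide, OO
Why: Acid-catalysed Dakin oxidation (Baeyer–Villiger-type aryl migration): hydrogen peroxide adds to the formyl carbon, the electron-rich ring A carbon ortho to O1 migrates to oxygen, and the formate is methanolysed in the same flask; hydrogen peroxide without a peracid is not expected to epoxidise the isolated terminal alkene, and the hindered TIPS aryl ether should tolerate the weakly acidic methanol.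

Step 10
Reactants: 21 (2S,3S)-5-allyl-2-Ar-3-methyl-2,3-dihydrobenzofuran-7-ol
Product: 22 (2S,3S)-5-allyl-2-Ar-7-methoxy-3-methyl-2,3-dihydrobenzofuran
Conditions: MeI, K2CO3, acetone, 40 °C
Reagents that add atoms: iodomethane, CI
Why: Williamson O-methylation of the only free phenol; K2CO3 in acetone leaves the TIPS ether on ring B untouched, which is what keeps the two phenolic oxygens distinguishable.

Step 11
Reactants: 22 (2S,3S)-5-allyl-2-Ar-7-methoxy-3-methyl-2,3-dihydrobenzofuran
Product: 23 (2S,3S)-2-Ar-7-methoxy-3-methyl-5-[(E)-prop-1-enyl]-2,3-dihydrobenzofuran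
Conditions: RuHCl(CO)(PPh3)3 (3 mol %), toluene, 80 °C
Reagents that add atoms: none
Why: Ruthenium hydride-catalysed alkene isomerisation by reversible hydrometalation and β-hydride elimination moves the double bond one position into conjugation with ring A and stops there, the E-propenyl arene being the thermodynamic product.

Step 12
Reactants: 23 (2S,3S)-2-Ar-7-methoxy-3-methyl-5-[(E)-prop-1-enyl]-2,3-dihydrobenzofuran
Product: 24 5-[(2S,3S)-7-methoxy-3-methyl-5-[(E)-prop-1-enyl]-2,3-dihydrobenzofuran-2-yl]-2,3-dimethoxyphenol (target)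
Conditions: Bu4NF, AcOH, THF, 0 → 23 °C
Reagents that add atoms: none
Why: Fluoride-induced cleavage of the aryl silyl ether, buffered with acetic acid so that the phenoxide is protonated at once, frees the ring B phenol and should leave both stereocentres and the E alkene unchanged.

**Compound list**
1 | 3-hydroxy-4,5-dimethoxybenzaldehyde | COc1cc(C=O)cc(O)c1OC | starting material
2 | 3,4-dimethoxy-5-(triisopropylsilyloxy)benzaldehyde | COc1cc(C=O)cc(O[Si](C(C)C)(C(C)C)C(C)C)c1OC | intermediate
3 | (E)-crotylboronic acid pinacol ester | C/C=C/CB1OC(C)(C)C(C)(C)O1 | starting material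
4 | O-pinacolboryl ether of 5 (not isolated) | C=C[C@H](C)[C@@H](c1cc(O[Si](C(C)C)(C(C)C)C(C)C)c(OC)c(OC)c1)OB1OC(C)(C)C(C)(C)O1 | intermediate
5 | (1S,2S)-1-[3,4-dimethoxy-5-(triisopropylsilyloxy)phenyl]-2-methylbut-3-en-1-ol | C=C[C@H](C)[C@@H](c1cc(O[Si](C(C)C)(C(C)C)C(C)C)c(OC)c(OC)c1)O | intermediate
6 | B-alkyl-9-borabicyclo[3.3.1]nonane adduct of 5 (not isolated) | B1(CC[C@H](C)[C@@H](c2cc(O[Si](C(C)C)(C(C)C)C(C)C)c(OC)c(OC)c2)O)C2CCCC1CCC2 | intermediate
7 | (1S,2S)-1-[3,4-dimethoxy-5-(triisopropylsilyloxy)phenyl]-2-methylbutane-1,4-diol | OCC[C@H](C)[C@@H](c1cc(O[Si](C(C)C)(C(C)C)C(C)C)c(OC)c(OC)c1)O | intermediate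
8 | (4S,5S)-5-aryl-4-methyltetrahydrofuran-2-ol, lactol, anomer mixture (not isolated) | OC1C[C@H](C)[C@@H](c2cc(O[Si](C(C)C)(C(C)C)C(C)C)c(OC)c(OC)c2)O1 | intermediate
9 | (4S,5S)-5-[3,4-dimethoxy-5-(triisopropylsilyloxy)phenyl]-4-methyldihydrofuran-2(3H)-one | O=C1C[C@H](C)[C@@H](c2cc(O[Si](C(C)C)(C(C)C)C(C)C)c(OC)c(OC)c2)O1 | intermediate
10 | pent-4-enal | C=CCCC=O | starting material
11 | lithium enolate of 9 (not isolated) | [Li]OC1=C[C@H](C)[C@@H](c2cc(O[Si](C(C)C)(C(C)C)C(C)C)c(OC)c(OC)c2)O1 | intermediate
12 | (4S,5S)-5-aryl-3-(1-hydroxypent-4-enyl)-4-methyldihydrofuran-2(3H)-one, mixture at C3 and the carbinol carbon | C=CCCC(O)C1[C@H](C)[C@@H](c2cc(O[Si](C(C)C)(C(C)C)C(C)C)c(OC)c(OC)c2)OC1=O | intermediate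
13 | methanesulfonate of 12 (not isolated) | C=CCCC(OS(C)(=O)=O)C1[C@H](C)[C@@H](c2cc(O[Si](C(C)C)(C(C)C)C(C)C)c(OC)c(OC)c2)OC1=O | intermediate
14 | (3E,4S,5S)-5-aryl-4-methyl-3-(pent-4-enylidene)dihydrofuran-2(3H)-one | C=CCC/C=C1\[C@H](C)[C@@H](c2cc(O[Si](C(C)C)(C(C)C)C(C)C)c(OC)c(OC)c2)OC1=O | intermediate
15 | lithium dienolate of 14 (not isolated) | C=CC/C=C/C1[C@H](C)[C@@H](c2cc(O[Si](C(C)C)(C(C)C)C(C)C)c(OC)c(OC)c2)OC=1O[Li] | intermediate
16 | tert-butyl{[(4S,5S)-5-aryl-4-methyl-3-[(1E)-penta-1,4-dien-1-yl]-4,5-dihydrofuran-2-yl]oxy}dimethylsilane | C=CC/C=C/C1[C@H](C)[C@@H](c2cc(O[Si](C(C)C)(C(C)C)C(C)C)c(OC)c(OC)c2)OC=1O[Si](C)(C)C(C)(C)C | intermediate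
17 | propynal | C#CC=O | starting material
18 | (2S,3S)-5-allyl-2-aryl-7a-(tert-butyldimethylsilyloxy)-3-methyl-2,3,5,7a-tetrahydrobenzofuran-7-carbaldehyde, mixture at C5 and C7a (not isolated) | C=CCC1C=C2[C@H](C)[C@@H](c3cc(O[Si](C(C)C)(C(C)C)C(C)C)c(OC)c(OC)c3)OC2(O[Si](C)(C)C(C)(C)C)C(C=O)=C1 | intermediate
19 | (2S,3S)-5-allyl-2-[3,4-dimethoxy-5-(triisopropylsilyloxy)phenyl]-3-methyl-2,3-dihydrobenzofuran-7-carbaldehyde | C=CCc1cc(C=O)c2c(c1)[C@H](C)[C@@H](c3cc(O[Si](C(C)C)(C(C)C)C(C)C)c(OC)c(OC)c3)O2 | intermediate
20 | (2S,3S)-5-allyl-2-aryl-3-methyl-2,3-dihydrobenzofuran-7-yl formate (not isolated) | C=CCc1cc(OC=O)c2c(c1)[C@H](C)[C@@H](c3cc(O[Si](C(C)C)(C(C)C)C(C)C)c(OC)c(OC)c3)O2 | intermediate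
21 | (2S,3S)-5-allyl-2-[3,4-dimethoxy-5-(triisopropylsilyloxy)phenyl]-3-methyl-2,3-dihydrobenzofuran-7-ol | C=CCc1cc(O)c2c(c1)[C@H](C)[C@@H](c3cc(O[Si](C(C)C)(C(C)C)C(C)C)c(OC)c(OC)c3)O2 | intermediate
22 | (2S,3S)-5-allyl-2-[3,4-dimethoxy-5-(triisopropylsilyloxy)phenyl]-7-methoxy-3-methyl-2,3-dihydrobenzofuran | C=CCc1cc(OC)c2c(c1)[C@H](C)[C@@H](c3cc(O[Si](C(C)C)(C(C)C)C(C)C)c(OC)c(OC)c3)O2 | intermediate
23 | (2S,3S)-2-[3,4-dimethoxy-5-(triisopropylsilyloxy)phenyl]-7-methoxy-3-methyl-5-[(E)-prop-1-enyl]-2,3-dihydrobenzofuran | C/C=C/c1cc(OC)c2c(c1)[C@H](C)[C@@H](c3cc(O[Si](C(C)C)(C(C)C)C(C)C)c(OC)c(OC)c3)O2 | intermediate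
24 | 5-[(2S,3S)-7-methoxy-3-methyl-5-[(E)-prop-1-enyl]-2,3-dihydrobenzofuran-2-yl]-2,3-dimethoxyphenol | C/C=C/c1cc(OC)c2c(c1)[C@H](C)[C@@H](c3cc(O)c(OC)c(OC)c3)O2 | target

**Totals and risks**
Total step count: 12. Longest linear sequence: 12 steps (1 to 24).

Step 8. What may go wrong: the diene may add to the formyl group of propynal (vinylogous aldol or hetero-cycloaddition) instead of the alkyne. The ynal may also oligomerise, or a stepwise Michael pathway with silyl transfer may stop at an open-chain adduct. The fallback sets out from diene 16 and uses methyl propiolate (toluene, 80 °C, then CSA), a dienophile with no competing carbonyl electrophile and the best documented partner for this diene class. The silyloxy cycloadduct F1 should lose silanol in the same way to give methyl (2S,3S)-5-allyl-2-aryl-3-methyl-2,3-dihydrobenzofuran-7-carboxylate F2. Reduction with iBu2AlH (CH2Cl2, −78 °C) would give the 7-hydroxymethyl compound F3, and MnO2 (CH2Cl2, 23 °C) would oxidise it to aldehyde 19, where the route is rejoined.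

Step 7. What may go wrong: the amide may add in conjugate fashion to the enoate, a proton other than C5–H may be removed, the dienolate may be silylated on carbon, or the ketene acetal may hydrolyse during isolation. The fallback sets out from alkylidene lactone 14 and inverts the order of events by soft enolisation with TBSOTf and Et3N (CH2Cl2, 0 °C). The carbonyl oxygen is silylated first and the amine then removes the C5 proton of the silyloxy-substituted allyl cation, the only position acidified in that ion. No strong base or nucleophile is present, and reversible proton transfer should favour the E diene. The sequence returns to 16 and makes no new compound (F0).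

Step 9. What may go wrong: the acidic methanol may remove the TIPS group or ionise the benzylic C2–O1 bond, or the peroxide may oxidise the electron-rich rings before aryl migration is complete. The fallback sets out from aldehyde 19 and replaces the one-flask acid-catalysed process by an acid-free two-stage sequence. A buffered peracid Baeyer–Villiger oxidation (mCPBA, 1.1 equiv, KHCO3, CH2Cl2, 0 °C) would be stopped at formate 20, which is isolated. The formate would then be cleaved under weakly basic conditions (KHCO3, MeOH, 0 °C) to phenol 21, where the route is rejoined. The remaining risk in this variant is epoxidation of the monosubstituted alkene, which low temperature and a single equivalent of peracid are meant to hold back. No new compound is made (F0).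

**Further compounds**
F1 | step 8 | methyl (2S,3S)-5-allyl-2-aryl-7a-(tert-butyldimethylsilyloxy)-3-methyl-2,3,5,7a-tetrahydrobenzofuran-7-carboxylate, cycloadduct, not isolated | C=CCC1C=C2[C@H](C)[C@@H](c3cc(O[Si](C(C)C)(C(C)C)C(C)C)c(OC)c(OC)c3)OC2(O[Si](C)(C)C(C)(C)C)C(C(=O)OC)=C1
F2 | step 8 | methyl (2S,3S)-5-allyl-2-[3,4-dimethoxy-5-(triisopropylsilyloxy)phenyl]-3-methyl-2,3-dihydrobenzofuran-7-carboxylate | C=CCc1cc(C(=O)OC)c2c(c1)[C@H](C)[C@@H](c3cc(O[Si](C(C)C)(C(C)C)C(C)C)c(OC)c(OC)c3)O2
F3 | step 8 | [(2S,3S)-5-allyl-2-[3,4-dimethoxy-5-(triisopropylsilyloxy)phenyl]-3-methyl-2,3-dihydrobenzofuran-7-yl]methanol | C=CCc1cc(CO)c2c(c1)[C@H](C)[C@@H](c3cc(O[Si](C(C)C)(C(C)C)C(C)C)c(OC)c(OC)c3)O2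
F0 | step 7 | none | none
F0 | step 9 | none | none
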